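The earlier runs and the new flask were generated by integration on assumed constants.

The constants of the working round were hidden, so I had to get what I could from Tuesday's curve.

| flask | substrate | partner | free catalyst | remark |
|---|---|---|---|---|
| Tuesday's | 1.5 M | 2 equiv | 0.2 mol% | run made earlier |
| flask | 1.5 M | 1.00 equiv | 0.2 mol% |  |

- Tuesday's (time / min: product / %, substrate / %): 0.200: 6.0, 94.2; 0.333: 7.5, 89.1; 0.417: 11.7, 87.8; 0.667: 20.3, 80.4; 1.00: 30.6, 69.9; 1.50: 41.5, 55.4; 2.50: 70.6, 29.7

(scatter of a reading: 1 percentage point)

- a species is counted by the substrate in it: one idle complex counts as two
- on the list of suspects stand: substrate + free catalyst -> catalyst intermediate A; partner + catalyst intermediate A <-> catalyst intermediate B; catalyst intermediate B -> free catalyst + product; substrate + catalyst intermediate A <-> idle complex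
- no earlier run changes the charge of free catalyst; that part of a forecast is a guess
- no earlier run changes the charge of partner; that part of a forecast is a guess

- apparent order in partner when 30 % of the substrate are converted (percent change of the rate of making product for one percent more partner charged)
- apparent order in free catalyst when 30 % of the substrate are converted (percent change of the rate of making product for one percent more free catalyst charged)
- factor on the rate of making product when 30 % of the substrate are converted if free catalyst is charged twice over

In Tuesday's run, product rose by 0.306 min⁻¹ of the charge up to 1.00 min, then by 0.267 min⁻¹ up to 2.50 min. Meanwhile, partner averaged 1.85 and then 1.49 equivalents of the substrate charged. Putting the whole fall down to partner, with substrate's share unseparated, I read an order of 0.649 in the partner standing, a rough reading given the scatter.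

I then let the order fall as partner rises, order = h/(h + partner). At the mean of 1.67 equivalents, this put h at 3.08, and h was my weak link. In the new flask, partner stands at 0.700 equivalents at 30 % conversion, so the order in partner standing came to 0.815.

The question, however, counts percent of partner charged. Converted substrate takes partner one for one, so I defined the lever, the percent change in partner standing for one percent more partner charged, which is the charge over what stands: 1.43. This is more than one, and it carried my number to 1.16.

The forecast differs from mine: it gave 0.6 for partner, saying “so the order should be higher, about 0.6–0.7”. For free catalyst it gave 1 and a factor of 2.

The flask gave 1.2 for partner, 1.0 for free catalyst and a factor of 2.01.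

    substrate + free catalyst → catalyst intermediate A (k = 10.0 M⁻¹ s⁻¹)
    partner + catalyst intermediate A ⇌ catalyst intermediate B (K = 0.590 M⁻¹, k = 6.80 M⁻¹ s⁻¹)
    catalyst intermediate B → free catalyst + product (k = 19.0 s⁻¹)
    substrate + catalyst intermediate A ⇌ idle complex, settled at all times (K = 1.70 M⁻¹)

Divided by the lever, 1.2 becomes 0.805 per percent of partner standing at 1.78 min, when product was forming at 0.155 min⁻¹ of the charge. Tuesday's lever is 1.18, smaller than this flask's, and on the order read there it gives 0.763.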